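The constants were drawn at random within sensible limits; no experiment stands behind them.

Maple runs hotter than alder, on the same charges and for the same time.

- maple: substrate 0.50 mM; partner 1.50 equiv; protic impurity 0.0100 mM; temperature 55 °C; time 80 s
- alder: substrate 0.50 mM; partner 1.50 equiv; protic impurity 0.0100 mM; temperature 40 °C; time 80 s

    substrate + partner ⇌ adduct (K1 = 2880 M⁻¹, k1 = 7990 M⁻¹ s⁻¹, Ea1 = 20.0 kJ mol⁻¹, ΔH1 = −4.00 kJ mol⁻¹)
    adduct → target (k2 = 0.0825 s⁻¹, Ea2 = 88.0 kJ mol⁻¹)
    adduct → side product (k3 = 0.0577 s⁻¹, Ea3 = 88.0 kJ mol⁻¹)
    partner + protic impurity → quenched reagent (k4 = 3080 M⁻¹ s⁻¹, Ea4 = 25.0 kJ mol⁻¹)
    (constants at 40 °C)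

1. the flask with the highest amount of target, in percent of the substrate charged ("all alike" if they lie within 1.5 percentage points) (maple / alder / all alike)
2. final target, as a percentage of the substrate charged, in maple
3. final target, as a percentage of the substrate charged, in alder

- the constants hold at 40 °C; other temperatures follow from the activation energies and enthalpies

The quantity to carry is the branch share, the fraction of decaying adduct that leaves as target (the selectivity of the adduct): 58.8%. The activation energies of the two exits differ by 0 kJ mol⁻¹, so the branch share is the same in both flasks.

The ladder is reckoned here for alder, where the constants stand as given, with [partner] at its charge of 0.750 mM, rung by rung: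

binding of substrate, half-life 0.116 s
back reaction of adduct, half-life 0.250 s
quenching of protic impurity, half-life 0.300 s
decay of adduct through both exits, half-life 4.94 s

Binding and its reverse run far faster than the adduct decays, so in alder substrate and adduct behave as one pool in pre-equilibrium. With substrate consumed and the protic impurity quenched, [partner] in alder comes to 0.240 mM; the 0.0100 mM of partner claimed by the protic impurity is far less than the excess of 0.250 mM. This reckoning holds [partner] at that level:

adduct share of the pool: 40.9%
pool decay constant: 0.0573 s⁻¹, half-life 12.1 s
pool left in alder after 80 s: 1.02%
target in alder: 58.2%

Maple is hotter, and the exits have a higher activation energy than binding, so this reckoning takes the pool in maple as consumed and commits to the branch share, 58.8%, for that flask. The gap of 0.6 percentage points lies within the margin, so the flasks count as alike.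

The forecast says all alike, with 58.8% in maple and 58.4% in alder, on the ground that “Steps 2 and 3 have equal activation energies, so the split stays fixed”. Its alder figure and the 58.2% reckoned here differ by 0.20 points.

The simulation gives all alike, with 58.8% in maple and 58.4% in alder. In maple, half of the turnover to target was done by 2.14 s, and at 40.0 s substrate and adduct stood at 0% and 0%, with the yield level with the branch share. In alder, substrate 0.427% and adduct 0.289% remained at 80.0 s, and the branch share of the rest is 58.4%. The neighbour of maple charged with 0.900 equiv of partner kept 12.0% of its substrate unconverted; the branch share of the remainder is 51.7%, and that flask made 51.8% target.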